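**Retrosynthetic overview**

1. End game: target 14 comes from hydrogenolysis of bis-benzyl ether 13, made by 5-O-methylation after selective 7-O-benzylation of 5,7-dihydroxyflavone 11. Ring C (O1–C2 bond) comes from acid cyclodehydration of the 2-methoxy-1,3-diketone 10 onto either of two equivalent ortho hydroxyls.
2. Feature the strategy rests on: ring A is a fully substituted phloroglucinol, with oxygen on C5, C7 and C8a, the acyl carbon C4 on C4a, and methoxy groups on C6 and C8. It is symmetric about the C4a–C7 axis and is the aromatized Claisen-folding product of a poly-β-carbonyl chain that already carries OMe on every second carbon.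
3. Key disconnection C4a–C8a: ring A comes from a magnesium-templated Claisen cyclization of the ring-opened 2-pyranone 8, a masked methyl 3,5,7,9-tetraoxo ester.
4. Pyranone 8 comes from two polyanion Claisen acylations of 6-methylpyranone 5 (methyl methoxyacetate, then methyl 4-(benzyloxy)benzoate). Pyranone 5 comes from self-Claisen condensation of methyl methoxyacetate, γ-acetylation of the β-keto ester dianion and lactonization.
5. Ring order: sacrificial pyranone, then ring A, then ring C; ring B arrives intact in the benzoate.

Key step: step 6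

Remark on the chemistry: compounds 2, 4, 8, 9 and 10 carry enolizable CH(OMe) centres between carbonyl groups. They are racemic (or epimer mixtures), are drawn as keto tautomers, and none of these centres survives in the target, which has no stereocenter.

**Route**

Step 1
Reactants: 1 methyl methoxyacetate (two molecules)
Product: 2 methyl 2,4-dimethoxy-3-oxobutanoate
Conditions: NaH (0.55 equiv per ester), cat. MeOH, PhMe, 60 °C; then aq. HCl, 0 °C
Reagents that add atoms: none
Why: Claisen self-condensation of an α-alkoxy ester, in which the doubly activated C2–H of the product is removed irreversibly by NaH and pulls the equilibrium to the β-keto ester.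

Step 2
Reactants: 2 methyl 2,4-dimethoxy-3-oxobutanoate; 3 N-methoxy-N-methylacetamide
Product: 4 methyl 2,4-dimethoxy-3,5-dioxohexanoate
Conditions: LiN(i-Pr)2 (2.2 equiv), THF, −78 to 0 °C; then 3, −78 to 0 °C; aq. HCl
Reagents that add atoms: none
Why: γ-Acylation of a β-keto ester dianion, where the second deprotonation can only occur at the C4 methylene and the N-methoxy-N-methylamide gives a chelated tetrahedral adduct that holds until work-up, so the acidic product cannot quench the dianion.

Step 3
Reactants: 4 methyl 2,4-dimethoxy-3,5-dioxohexanoate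
Product: 5 4-hydroxy-3,5-dimethoxy-6-methyl-2H-pyran-2-one
Conditions: DBU (1.5 equiv), PhMe, 80 °C; then aq. HCl
Reagents that add atoms: none
Why: Base-mediated lactonization of a 3,5-dioxo ester (O-acylation of the C5 enolate by the ester, six-membered closure with loss of methanol), the standard entry to 4-hydroxy-2-pyranones.

Step 4
Reactants: 5 4-hydroxy-3,5-dimethoxy-6-methyl-2H-pyran-2-one; 1 methyl methoxyacetate
Product: 6 4-hydroxy-3,5-dimethoxy-6-(3-methoxy-2-oxopropyl)-2H-pyran-2-one
Conditions: LiN(i-Pr)2 (3.1 equiv), THF, −78 to −20 °C; then 1, −78 °C to rt; aq. HCl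
Reagents that add atoms: none
Why: Claisen acylation of the dianion of a 4-hydroxy-6-methyl-2-pyranone at the exocyclic 6-methylene, its only carbon acid site since C3 and C5 carry OMe, with the third equivalent of base taking up the acidic proton of the new β-dicarbonyl unit.

Step 5
Reactants: 6 4-hydroxy-3,5-dimethoxy-6-(3-methoxy-2-oxopropyl)-2H-pyran-2-one; 7 methyl 4-(benzyloxy)benzoate
Product: 8 6-{4-[4-(benzyloxy)phenyl]-3-methoxy-2,4-dioxobutyl}-4-hydroxy-3,5-dimethoxy-2H-pyran-2-one
Conditions: LiN(i-Pr)2 (4.2 equiv), THF, −78 to 0 °C; then 7, 0 °C to rt; aq. HCl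
Reagents that add atoms: none
Why: Terminal aroylation of the trianion of a 6-(2-oxoalkyl)-4-hydroxy-2-pyranone (polyanion Claisen condensation), in which the last-formed and least stabilized carbanion at the CH2OMe terminus is the most nucleophilic site and the benzoate has no α-hydrogen.

Step 6
Reactants: 8 6-{4-[4-(benzyloxy)phenyl]-3-methoxy-2,4-dioxobutyl}-4-hydroxy-3,5-dimethoxy-2H-pyran-2-one
Product: 10 1-[4-(benzyloxy)phenyl]-2-methoxy-3-(2,4,6-trihydroxy-3,5-dimethoxyphenyl)propane-1,3-dione, via open-chain tetraoxo ester 9 (not isolated)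
Conditions: Mg(OMe)2 (8 equiv), degassed MeOH, reflux, N2; then cold 1 M HCl
Reagents that add atoms: none
Why: Proposed new method: methoxide delivered from magnesium adds to the lactone carbonyl and opens pyranone 8 to the magnesium chelate of methyl tetraoxo ester 9, whose only methylene (future C4a, between the future C4 and C5 carbonyls) is the most acidic carbon; its carbanion attacks the ester carbonyl (future C8a), methoxide leaves and the cyclohexanetrione enolizes to the aromatic ring A. The closest known reaction type is the Mg(OMe)2-mediated Claisen cyclization of 6-(2-oxoalkyl)-4-hydroxy-2-pyranones (masked 3,5,7-trioxo esters) to acylphloroglucinols, which has not been shown for chains bearing OMe on alternate carbons. Ring A is closed by C4a–C8a bond formation in a six-membered exo-trig acyl substitution of Dieckmann type. No stereocenter is created; the side-chain CH(OMe) centre stays racemic and becomes sp2 in step 7. The step needs Claisen closure to win over the three six-membered aldol closures and over retro-Claisen methanolysis: each aldol nucleophile (the carbons that become C8, C6 and C3) already bears OMe and would become a quaternary centre whose adduct cannot dehydrate to an arene, so those closures should stay reversible and only the Claisen path reaches an aromatic sink. Magnesium chelation should keep every 1,3-dicarbonyl unit enolized, shielding it from cleavage, and hold the ester near the central enolate.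

Step 7
Reactants: 10 1-[4-(benzyloxy)phenyl]-2-methoxy-3-(2,4,6-trihydroxy-3,5-dimethoxyphenyl)propane-1,3-dione
Product: 11 2-[4-(benzyloxy)phenyl]-5,7-dihydroxy-3,6,8-trimethoxy-4H-chromen-4-one
Conditions: p-TsOH·H2O (0.2 equiv), PhMe, 80 °C, N2
Reagents that add atoms: none
Why: Acid-catalysed cyclodehydration of an o-hydroxyaryl 1,3-diketone (second stage of a Baker–Venkataraman flavone synthesis), in which an ortho hydroxyl adds to the aroyl carbonyl and water is lost; the two ortho hydroxyls are equivalent by the symmetry of ring A, so a single flavone should result.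

Step 8
Reactants: 11 2-[4-(benzyloxy)phenyl]-5,7-dihydroxy-3,6,8-trimethoxy-4H-chromen-4-one
Product: 12 7-(benzyloxy)-2-[4-(benzyloxy)phenyl]-5-hydroxy-3,6,8-trimethoxy-4H-chromen-4-one
Conditions: BnBr (1.05 equiv), K2CO3 (1.1 equiv), acetone, 50 °C
Reagents that add atoms: benzyl bromide, BrCc1ccccc1
Why: Selective Williamson etherification, since the 7-OH is the more acidic vinylogous acid and is free whereas the 5-OH is locked in a hydrogen bond to the C4 carbonyl.

Step 9
Reactants: 12 7-(benzyloxy)-2-[4-(benzyloxy)phenyl]-5-hydroxy-3,6,8-trimethoxy-4H-chromen-4-one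
Product: 13 7-(benzyloxy)-2-[4-(benzyloxy)phenyl]-3,5,6,8-tetramethoxy-4H-chromen-4-one
Conditions: MeI (5 equiv), K2CO3 (3 equiv), DMF, 50 °C
Reagents that add atoms: iodomethane, CI
Why: Williamson O-methylation of the chelated 5-hydroxyl under forcing conditions, the only free hydroxyl left in the molecule.

Step 10
Reactants: 13 7-(benzyloxy)-2-[4-(benzyloxy)phenyl]-3,5,6,8-tetramethoxy-4H-chromen-4-one
Product: 14 7-hydroxy-2-(4-hydroxyphenyl)-3,5,6,8-tetramethoxy-4H-chromen-4-one
Conditions: H2 (1 atm), 10% Pd/C, EtOAc–MeOH, rt
Reagents that add atoms: none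
Why: Catalytic hydrogenolysis of both benzyl aryl ethers, under which the tetrasubstituted chromone C2=C3 bond and the aryl methyl ethers should be inert.

**Compound list**

1 | methyl methoxyacetate | COCC(=O)OC | starting material
2 | methyl 2,4-dimethoxy-3-oxobutanoate (racemic, enolizable) | COCC(=O)C(OC)C(=O)OC | intermediate
3 | N-methoxy-N-methylacetamide | CC(=O)N(C)OC | starting material
4 | methyl 2,4-dimethoxy-3,5-dioxohexanoate (epimer mixture, enolizable) | CC(=O)C(OC)C(=O)C(OC)C(=O)OC | intermediate
5 | 4-hydroxy-3,5-dimethoxy-6-methyl-2H-pyran-2-one | CC1=C(OC)C(O)=C(OC)C(=O)O1 | intermediate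
6 | 4-hydroxy-3,5-dimethoxy-6-(3-methoxy-2-oxopropyl)-2H-pyran-2-one | COCC(=O)CC1=C(OC)C(O)=C(OC)C(=O)O1 | intermediate
7 | methyl 4-(benzyloxy)benzoate | COC(=O)c1ccc(OCc2ccccc2)cc1 | starting material
8 | 6-{4-[4-(benzyloxy)phenyl]-3-methoxy-2,4-dioxobutyl}-4-hydroxy-3,5-dimethoxy-2H-pyran-2-one (racemic, enolizable) | COC(C(=O)CC1=C(OC)C(O)=C(OC)C(=O)O1)C(=O)c1ccc(OCc2ccccc2)cc1 | intermediate
9 | methyl 9-[4-(benzyloxy)phenyl]-2,4,8-trimethoxy-3,5,7,9-tetraoxononanoate (magnesium chelate in the flask, epimer mixture) | COC(=O)C(OC)C(=O)C(OC)C(=O)CC(=O)C(OC)C(=O)c1ccc(OCc2ccccc2)cc1 | intermediate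
10 | 1-[4-(benzyloxy)phenyl]-2-methoxy-3-(2,4,6-trihydroxy-3,5-dimethoxyphenyl)propane-1,3-dione (racemic, enolizable) | COC(C(=O)c1ccc(OCc2ccccc2)cc1)C(=O)c1c(O)c(OC)c(O)c(OC)c1O | intermediate
11 | 2-[4-(benzyloxy)phenyl]-5,7-dihydroxy-3,6,8-trimethoxy-4H-chromen-4-one | COc1c(O)c(OC)c2oc(-c3ccc(OCc4ccccc4)cc3)c(OC)c(=O)c2c1O | intermediate
12 | 7-(benzyloxy)-2-[4-(benzyloxy)phenyl]-5-hydroxy-3,6,8-trimethoxy-4H-chromen-4-one | COc1c(OCc2ccccc2)c(OC)c2oc(-c3ccc(OCc4ccccc4)cc3)c(OC)c(=O)c2c1O | intermediate
13 | 7-(benzyloxy)-2-[4-(benzyloxy)phenyl]-3,5,6,8-tetramethoxy-4H-chromen-4-one | COc1c(OCc2ccccc2)c(OC)c2oc(-c3ccc(OCc4ccccc4)cc3)c(OC)c(=O)c2c1OC | intermediate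
14 | 7-hydroxy-2-(4-hydroxyphenyl)-3,5,6,8-tetramethoxy-4H-chromen-4-one | COc1c(O)c(OC)c2oc(-c3ccc(O)cc3)c(OC)c(=O)c2c1OC | target

**Totals and risks**

Total step count: 10. Longest linear sequence: 10 steps (1 to 14); the partners 3 and 7 are purchased.

Steps most likely to fail:

1. Step 6 (proposed new method). The pyranone anion may resist methanolysis, or the opened chain may be lost to retro-Claisen cleavage of the aroyl group, to non-aromatizable aldol dead ends, or to air oxidation of the electron-rich product, instead of closing the C4a–C8a bond. The fallback uses known chemistry and installs the ring A methoxy groups on a preformed flavone. It sets out from 7: saponification (LiOH, THF–H2O) should give 4-(benzyloxy)benzoic acid F1, and dehydration with DCC in CH2Cl2 its anhydride, 4-(benzyloxy)benzoic anhydride F2. Allan–Robinson condensation of F2 and the potassium salt of F1 with 2-methoxy-1-(2,4,6-trihydroxyphenyl)ethan-1-one F3 (a catalogued ketone, otherwise the Hoesch product of phloroglucinol and methoxyacetonitrile) at 170 °C, followed by KOH in aqueous EtOH to cleave O-aroyl groups, should give 2-[4-(benzyloxy)phenyl]-5,7-dihydroxy-3-methoxy-4H-chromen-4-one F4. Bromination with Br2 in AcOH should take place at C6 and C8 of the activated ring A to give 2-[4-(benzyloxy)phenyl]-6,8-dibromo-5,7-dihydroxy-3-methoxy-4H-chromen-4-one F5. Copper-mediated methoxy-debromination (NaOMe, CuBr, DMF–MeOH, 100 °C), a substitution known for 6,8-dibromo-5,7-dihydroxyflavones, should then give 11, where the route is rejoined at step 8.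

2. Step 5. Trianion formation may be incomplete, and attack on the deactivated 4-alkoxybenzoate may be slow enough for proton transfer and decomposition of the polyanion to take over. The fallback replaces the Claisen acylation by aldol addition and oxidation. It sets out from 6: the same trianion (LiN(i-Pr)2, THF, −78 °C) is added to 4-(benzyloxy)benzaldehyde, a far better electrophile, to give 6-{4-[4-(benzyloxy)phenyl]-4-hydroxy-3-methoxy-2-oxobutyl}-4-hydroxy-3,5-dimethoxy-2H-pyran-2-one F6 as an inconsequential diastereomer mixture. Oxidation of the benzylic β-hydroxy ketone with IBX (EtOAc, 75 °C) should give the β-diketone 8, rejoining the route before step 6.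

3. Step 4. The enolizable ester may transfer a proton to the pyranone dianion or condense with itself faster than it acylates the 6-methylene. The fallback again trades acylation for aldol addition and oxidation. It sets out from 5: the dianion is added to freshly distilled methoxyacetaldehyde at −78 °C to give 4-hydroxy-6-(2-hydroxy-3-methoxypropyl)-3,5-dimethoxy-2H-pyran-2-one F7. Oxidation of the secondary alcohol with IBX (DMSO, rt) should give ketone 6, rejoining the route before step 5.

**Further compounds**

F1 | step 6 | 4-(benzyloxy)benzoic acid | OC(=O)c1ccc(OCc2ccccc2)cc1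
F2 | step 6 | 4-(benzyloxy)benzoic anhydride | O=C(OC(=O)c1ccc(OCc2ccccc2)cc1)c1ccc(OCc2ccccc2)cc1
F3 | step 6 | 2-methoxy-1-(2,4,6-trihydroxyphenyl)ethan-1-one | COCC(=O)c1c(O)cc(O)cc1O
F4 | step 6 | 2-[4-(benzyloxy)phenyl]-5,7-dihydroxy-3-methoxy-4H-chromen-4-one | COc1c(-c2ccc(OCc3ccccc3)cc2)oc2cc(O)cc(O)c2c1=O
F5 | step 6 | 2-[4-(benzyloxy)phenyl]-6,8-dibromo-5,7-dihydroxy-3-methoxy-4H-chromen-4-one | COc1c(-c2ccc(OCc3ccccc3)cc2)oc2c(Br)c(O)c(Br)c(O)c2c1=O
F6 | step 5 | 6-{4-[4-(benzyloxy)phenyl]-4-hydroxy-3-methoxy-2-oxobutyl}-4-hydroxy-3,5-dimethoxy-2H-pyran-2-one (diastereomer mixture, racemic) | COC(C(=O)CC1=C(OC)C(O)=C(OC)C(=O)O1)C(O)c1ccc(OCc2ccccc2)cc1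
F7 | step 4 | 4-hydroxy-6-(2-hydroxy-3-methoxypropyl)-3,5-dimethoxy-2H-pyran-2-one (racemic) | COCC(O)CC1=C(OC)C(O)=C(OC)C(=O)O1
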